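## The problem

Compound 31 is a (3R)-isoflavan in which a 5,7-dimethoxy-6-prenylchroman (ring A fused to the pyran ring) is joined through the C3–C1' single bond to a 2-hydroxy-3-prenyl-1,4-benzoquinone (ring B: carbonyls at C2' and C5', hydroxyl at C4', prenyl at C3', hydrogen at C6'). C3 is the only stereocentre; it lies between two methylene groups, no neighbour can relay chirality to it, and it must therefore be set by a catalyst and then carried as a spectator. It is safe while ring B is absent or aromatic, but in the quinone its hydrogen is vinylogously acidic (C3–C1'=C6'–C5'=O), so the quinone should appear last and without strong base. Both prenyl groups are trisubstituted alkenes that do not tolerate strong acid, electrophilic oxidants or unselective hydrogenation, and a hydroxyquinone with an ortho prenyl group cyclises to a pyran under acid; acid-labile phenol protection next to a prenyl group is therefore unwelcome. Ring B is pentasubstituted, with three oxygens and a prenyl group wedged between two of them, a pattern that electrophilic prenylation or stepwise oxidation of a simpler arene would deliver with poor regiocontrol. What opens the problem is ring B itself: the oxygens on C2' and C5' are para, which are the positions of the carbene carbon and of a carbonyl ligand in a chromium benzannulation; C3' and C4' are adjacent and can be the two carbons of an alkyne; C1'–C6' can be a 1,1-disubstituted vinyl group on C3; and a boronate on the alkyne can stand in for the C4' oxygen. Ring A is a symmetrical 1,3,5-trioxygenated arene whose prenyl group lies between two methoxy groups, which suits directed lithiation.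

## Retrosynthesis

**Quinone oxidation level (31 ⇒ 29).** No skeletal bond is cut; the C2' methyl ether and two electrons are traded. Target 31 is taken back to the catechol monomethyl ether 29, the ortho-quinone 30 being the expected link. This is preferred to a Lewis-acid demethylation, which could not tell the C2' methyl ether from the two on ring A. Ring B stays aromatic until the end, so C3–H is not acidic before the last step. The forward reaction must stop at the quinone and run cold, with water present and without strong acid.

**C4'–O from C4'–B (29 ⇒ 28).** The C4' hydroxyl is traced to a pinacolboronate. An oxygen substituent cannot be carried on an alkyne through a benzannulation, whereas a boronate can and also controls the orientation. The forward step is a C–B oxidation that spares two trisubstituted alkenes.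

**Ring B (28 ⇒ 21 + 26).** Three bonds are cut, C2'–C3', C4'–C5' and C5'–C6', and C5' leaves as carbon monoxide. The neighbouring cut at C3–C1' would demand a finished pentasubstituted ring B, with its prenylation problem, and a stereocontrolled coupling at a secondary alkyl carbon. The benzannulation instead fixes every ring B substituent by mechanism. The precursors are much simpler: carbene complex 21 carries the chroman and the stereocentre but no ring B, and alkynylboronate 26 has seven carbons. The forward reaction has to insert the alkyne in one orientation.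

**Carbene complex (21 ⇒ 19 + 17 ⇒ 16 ⇒ 15).** The bond between the carbene carbon and C1' and the O–methyl bond are cut, giving vinyllithium 19 and Cr(CO)6 17. Both C2' and C5' thus come from CO ligands of 17. Vinyllithium 19 is traced by a Shapiro reaction to trisylhydrazone 16 of methyl ketone 15; the methyl carbon becomes C6'. This is preferred to a vinyl halide, which would need a Markovnikov hydrohalogenation of an alkyne in the presence of prenyl groups. The forward sequence must deprotonate only on the methyl side, so that C3 is untouched.

**Methyl ketone (15 ⇒ 13 ⇒ 11).** The CO–CH3 bond is cut. The ketone is a beta-aryloxy ketone, so its enolisation towards C3 would open the pyran ring and racemise. The Weinreb amide 13 is therefore placed between acid 11 and ketone 15, and no excess of a basic organometallic ever meets the ketone.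

**Stereocentre (11 ⇒ 10).** The C3–H and C4–H bonds are removed, leading to the achiral chromene acid 10. The carboxyl group serves twice: it directs the asymmetric hydrogenation and it is the future C1'. Setting C3 here, before ring B exists, avoids hydrogenating a hindered 3-aryl chromene. The forward reaction must leave the prenyl alkene alone.

**Pyran ring (10 ⇒ 9 ⇒ 7 + 8).** O1–C2 and C3–C4 are cut, which leads through enal 9 to salicylaldehyde 7 and acrolein 8. The order of events is phenoxide conjugate addition and then intramolecular aldol condensation. The alternative amine-catalysed annulation with an acrylate ester needs an intermolecular attack on a deactivated aldehyde, and a tert-butyl ester would later need acid next to a prenyl group. The price of the acrolein route is one mild oxidation, 9 to 10.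

**Ring A (7 ⇒ 6 ⇒ 5 ⇒ 2 ⇒ 1 + 3).** The aryl–CHO bond is cut first; the two ortho positions of phenol 6 are equivalent, so formylation has one outcome. The aryl–prenyl bond is cut next: aryllithium 4, formed between the two methoxy groups of silyl ether 2, is allylated by prenyl bromide 3. This places the prenyl group by symmetry and without acid, which Friedel–Crafts prenylation of 1 would not.

**Alkynylboronate (26 ⇒ 23 ⇒ 3 + 22).** The C(sp)–B bond and the propargylic C–C bond are cut, giving enyne 23 and then prenyl bromide 3 and ethynylmagnesium bromide 22. Both forward steps are routine acetylide chemistry.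

## Roads not taken

**Alternative 1:** The cut is in the pyran ring, at C3–C4 and O1–C2. A chiral isothiourea turns the ring B arylacetic acid A2, activated as its pivalic mixed anhydride, into an ammonium enolate. This adds to the ortho-quinone methide A4 released by base from sulfone A3, and the phenoxide is then acylated, closing the 3-aryl-dihydrocoumarin A1.
- Merits: the step is convergent, catalytic and metal-free, and it forms the heterocycle and C3 together. A3 would come from phenol 6 of the present route.
- Weak points: ring B arrives as a bis-MOM resorcinol without the C5' oxygen, so MOM removal by acid next to an ortho prenyl group and a late para-oxidation of the C2' phenol are both needed. C3 in A1 is benzylic and alpha to a lactone carbonyl, hence labile under the basic conditions of its own formation. The lactone carbonyl must then be removed by reduction and re-closure. The enolate of A2 and the quinone methide A4 are both flanked by ortho substituents.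
- Comparison: this road is better in convergence and in having a catalytic, stereo-defining key step. The chosen plan uses a stoichiometric amount of chromium and sets C3 in a separate hydrogenation. Against that it builds the full oxygen pattern of ring B regiospecifically, needs no protecting group on ring B and never makes C3 acidic before the last step.

**Alternative 2:** The cut is at C3–C1' together with a temporary C4–O bond. Tetravalent titanium (TiCl4/Ti(OiPr)4) chelates quinone A6; C3 of chromene A7 attacks quinone C5, and the neighbouring carbonyl oxygen traps the C4 cation, giving the cis-pterocarpan A5. The benzylic C4–O bond is then cleaved reductively and ring B is oxidised.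
- Merits: this is the shortest road. The two halves are joined directly, all three ring B oxygens are present, and A7 is about two steps from aldehyde 7.
- Weak points: the absolute configuration rests on a stoichiometric chiral titanium Lewis acid (a TADDOL titanate), whose selectivity depends on the substrate. The very electron-rich A7 ionises easily and may give other cycloadducts or oligomers. The orientation on A6 depends on chelation next to a prenyl group. Hydrogenolysis of the benzylic C4–O bond would saturate both prenyl groups, and dissolving-metal cleavage endangers the arenes.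
- Comparison: in step count and convergence this road is clearly better. The chosen plan sets against it a dependable source of absolute configuration, a ring B orientation fixed by mechanism and no reductive step after the prenyl groups are in place.

**Alternative 3:** The cut is the aryl ether bond O1–C8a. Pd(OAc)2 with a chiral phosphine couples one enantiotopic hydroxyl of diol triflate A9 with C8a, closing the pyran ring and fixing a quaternary C3 in the chromanyl methanol A8.
- Merits: the key step is catalytic and enantioselective, and intramolecular C–O coupling is robust. The diol comes from simple malonate chemistry.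
- Weak points: the target has a hydrogen at C3, so the hydroxymethyl group must be excised with retention. That means oxidation to the aldehyde and decarbonylation with stoichiometric RhCl(PPh3)3 at a hindered neopentyl centre; a radical decarboxylation would scramble C3. Ring B again lacks the C5' oxygen and carries MOM groups, and the electron-rich, ortho-substituted triflate should add slowly to zerovalent palladium.
- Comparison: its stereo-defining step is probably as reliable as the hydrogenation used here, and it needs no chromium. But it spends two or three steps removing a carbon it introduced and inherits the ring B oxidation and deprotection problems of alternative 1. The chosen plan has no sacrificial atoms and no ring B protecting groups.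

Key step: step 14

Assumption: Ru(OAc)2[(R)-BINAP] is assumed to deliver hydrogen to the face of 10 that gives (S)-11, by analogy with its facial preference for (E)-2-alkylalk-2-enoic acids; if the sense proves opposite, Ru(OAc)2[(S)-BINAP] is used and nothing else changes.

Remarks on names:
- Prenyl = 3-methylbut-2-en-1-yl; chroman = 3,4-dihydro-2H-chromene; Bpin = 4,4,5,5-tetramethyl-1,3,2-dioxaborolan-2-yl; TIPS = triisopropylsilyl.
- Isoflavan locants are used: C1' is bonded to C3, and C2' and C5' carry the quinone carbonyls.
- The C3 descriptor changes from S (11 to 15) to R (16 onwards) only because the CIP priorities change; the spatial arrangement is the same throughout.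

## Route

Step 1
Reactants: 1 3,5-dimethoxyphenol
Product: 2 (3,5-dimethoxyphenoxy)triisopropylsilane
Conditions: TIPSCl, imidazole, DMF, rt
Reagents that add atoms: chlorotriisopropylsilane (TIPSCl), CC(C)[Si](Cl)(C(C)C)C(C)C
Why: Silylation of a phenol; the bulky, weakly coordinating TIPS ether shields its own ortho positions from lithiation and withstands n-BuLi in step 2.

Step 2
Reactants: 2 (3,5-dimethoxyphenoxy)triisopropylsilane; 3 prenyl bromide (1-bromo-3-methylbut-2-ene)
Product: 5 [3,5-dimethoxy-4-(3-methylbut-2-en-1-yl)phenoxy]triisopropylsilane, via aryllithium 4 (not isolated)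
Conditions: n-BuLi, THF, 0 °C to rt; then CuBr·SMe2 (10 mol %), 3, −78 °C to rt
Reagents that add atoms: none
Why: Directed ortho-metalation of a 1,3-dimethoxyarene at the carbon between the two methoxy groups; copper-catalysed allylation of aryllithium 4 at the primary carbon of 3 (SN2 rather than SN2') should give the linear prenyl arene.

Step 3
Reactants: 5 [3,5-dimethoxy-4-(3-methylbut-2-en-1-yl)phenoxy]triisopropylsilane
Product: 6 3,5-dimethoxy-4-(3-methylbut-2-en-1-yl)phenol
Conditions: Bu4NF, THF, 0 °C; aq NH4Cl
Reagents that add atoms: none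
Why: Fluoride cleavage of an aryl silyl ether, neutral towards the prenyl group and the methyl ethers.

Step 4
Reactants: 6 3,5-dimethoxy-4-(3-methylbut-2-en-1-yl)phenol
Product: 7 6-hydroxy-2,4-dimethoxy-3-(3-methylbut-2-en-1-yl)benzaldehyde
Conditions: MgCl2, Et3N, (CH2O)n, MeCN, reflux
Reagents that add atoms: paraformaldehyde (as formaldehyde), C=O
Why: Magnesium-mediated ortho-formylation of a phenol (Casnati–Skattebøl): the magnesium phenoxide delivers formaldehyde to an ortho carbon and a second formaldehyde accepts hydride; the two ortho positions of 6 are equivalent and the para position is blocked, so one aldehyde should form.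

Step 5
Reactants: 7 6-hydroxy-2,4-dimethoxy-3-(3-methylbut-2-en-1-yl)benzaldehyde; 8 acrolein (prop-2-enal)
Product: 9 5,7-dimethoxy-6-(3-methylbut-2-en-1-yl)-2H-chromene-3-carbaldehyde
Conditions: K2CO3, 1,4-dioxane, reflux
Reagents that add atoms: none
Why: Oxa-Michael addition of the phenoxide to acrolein followed by intramolecular aldol condensation onto the aryl aldehyde closes the pyran ring (O1–C2 and C3–C4); the C–C bond forms intramolecularly, so the low electrophilicity of the electron-rich aldehyde matters little.

Step 6
Reactants: 9 5,7-dimethoxy-6-(3-methylbut-2-en-1-yl)-2H-chromene-3-carbaldehyde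
Product: 10 5,7-dimethoxy-6-(3-methylbut-2-en-1-yl)-2H-chromene-3-carboxylic acid
Conditions: NaClO2, NaH2PO4, 2-methylbut-2-ene (20 equiv), t-BuOH/H2O, 0 °C to rt
Reagents that add atoms: sodium chlorite, [Na+].[O-]Cl=O
Why: Pinnick oxidation of an enal to the acid; the large excess of 2-methylbut-2-ene should consume hypochlorous acid before it reaches the prenyl group or the electron-rich ring.

Step 7
Reactants: 10 5,7-dimethoxy-6-(3-methylbut-2-en-1-yl)-2H-chromene-3-carboxylic acid
Product: 11 (3S)-5,7-dimethoxy-6-(3-methylbut-2-en-1-yl)chroman-3-carboxylic acid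
Conditions: Ru(OAc)2[(R)-BINAP] (1 mol %), H2 (50 bar), MeOH, rt
Reagents that add atoms: none
Why: Carboxylate-directed asymmetric hydrogenation of an alpha,beta-unsaturated acid with Ru(OAc)2(BINAP): the substrate binds as a carboxylate and hydrogen is delivered to one face of C3=C4, which sets C3; the remote, non-coordinating prenyl alkene should not be reduced by this catalyst.

Step 8
Reactants: 11 (3S)-5,7-dimethoxy-6-(3-methylbut-2-en-1-yl)chroman-3-carboxylic acid
Product: 13 (3S)-N-methoxy-N-methyl-5,7-dimethoxy-6-(3-methylbut-2-en-1-yl)chroman-3-carboxamide, via acyl imidazolide 12 (not isolated)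
Conditions: CDI, CH2Cl2, rt; then MeNHOMe·HCl, rt
Reagents that add atoms: N,O-dimethylhydroxylamine hydrochloride, CNOC.Cl
Why: Amide formation through the acyl imidazolide; no base stronger than imidazole is present, so the C3–H alpha to the carbonyl should stay in place.

Step 9
Reactants: 13 (3S)-N-methoxy-N-methyl-5,7-dimethoxy-6-(3-methylbut-2-en-1-yl)chroman-3-carboxamide
Product: 15 1-[(3S)-5,7-dimethoxy-6-(3-methylbut-2-en-1-yl)chroman-3-yl]ethan-1-one, via bromomagnesium hemiaminal alkoxide 14 (not isolated)
Conditions: MeMgBr, THF, −10 to 0 °C; aq NH4Cl, 0 °C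
Reagents that add atoms: methylmagnesium bromide, C[Mg]Br
Why: Weinreb ketone synthesis: the chelated adduct 14 persists until the quench, so one methyl group is added and the beta-aryloxy ketone never meets the Grignard reagent; the cold, buffered work-up avoids enolisation towards C3.

Step 10
Reactants: 15 1-[(3S)-5,7-dimethoxy-6-(3-methylbut-2-en-1-yl)chroman-3-yl]ethan-1-one
Product: 16 N'-{(1E)-1-[(3R)-5,7-dimethoxy-6-(3-methylbut-2-en-1-yl)chroman-3-yl]ethylidene}-2,4,6-triisopropylbenzenesulfonohydrazide
Conditions: 2,4,6-iPr3C6H2SO2NHNH2, THF, rt, no acid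
Reagents that add atoms: 2,4,6-triisopropylbenzenesulfonohydrazide, CC(C)c1cc(C(C)C)c(S(=O)(=O)NN)c(C(C)C)c1
Why: Condensation of a methyl ketone with an arenesulfonylhydrazide without added acid; the E hydrazone, with the sulfonamide nitrogen on the methyl side, is expected on steric grounds and is the isomer needed for deprotonation at the methyl group.

Step 11
Reactants: 16 N'-{(1E)-1-[(3R)-5,7-dimethoxy-6-(3-methylbut-2-en-1-yl)chroman-3-yl]ethylidene}-2,4,6-triisopropylbenzenesulfonohydrazide; 17 chromium hexacarbonyl, Cr(CO)6
Product: 21 pentacarbonyl{1-methoxy-2-[(3R)-5,7-dimethoxy-6-(3-methylbut-2-en-1-yl)chroman-3-yl]prop-2-en-1-ylidene}chromium, via dilithiated hydrazone 18 (not isolated), via vinyllithium 19 (not isolated), via lithium acylchromate 20 (not isolated)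
Conditions: n-BuLi (2.1 equiv), THF, −78 °C then 0 °C; Cr(CO)6, 0 °C to rt; then Me3OBF4, CH2Cl2/H2O, 0 °C
Reagents that add atoms: trimethyloxonium tetrafluoroborate, C[O+](C)C.F[B-](F)(F)F
Why: Shapiro reaction: dianion 18 forms by deprotonation on the methyl side, syn to the sulfonamide nitrogen, and loses sulfinate and N2 to give the 1,1-disubstituted vinyllithium 19 without touching C3–H; addition of 19 to a CO ligand of Cr(CO)6 gives acylchromate 20, and O-methylation gives the Fischer carbene complex.

Step 12
Reactants: 3 prenyl bromide (1-bromo-3-methylbut-2-ene); 22 ethynylmagnesium bromide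
Product: 23 5-methylhex-4-en-1-yne
Conditions: CuCl (5 mol %), THF, 0 °C to rt
Reagents that add atoms: none
Why: Copper-catalysed coupling of an alkynyl Grignard reagent with an allylic bromide at its primary carbon, a standard entry to skipped enynes.

Step 13
Reactants: 23 5-methylhex-4-en-1-yne
Product: 26 4,4,5,5-tetramethyl-2-(5-methylhex-4-en-1-yn-1-yl)-1,3,2-dioxaborolane, via lithium acetylide 24 (not isolated), via lithium alkynylborate 25 (not isolated)
Conditions: n-BuLi, THF, −78 °C; iPrOBpin, −78 °C; HCl in Et2O, −78 °C to rt
Reagents that add atoms: 2-isopropoxy-4,4,5,5-tetramethyl-1,3,2-dioxaborolane (iPrOBpin), CC(C)OB1OC(C)(C)C(C)(C)O1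
Why: Deprotonation of the terminal alkyne, capture by the borate ester and collapse of ate complex 25 with anhydrous acid, which avoids hydrolysis of the alkynyl C–B bond.

Step 14
Reactants: 21 pentacarbonyl{1-methoxy-2-[(3R)-5,7-dimethoxy-6-(3-methylbut-2-en-1-yl)chroman-3-yl]prop-2-en-1-ylidene}chromium; 26 4,4,5,5-tetramethyl-2-(5-methylhex-4-en-1-yn-1-yl)-1,3,2-dioxaborolane
Product: 28 4-methoxy-5-[(3R)-5,7-dimethoxy-6-(3-methylbut-2-en-1-yl)chroman-3-yl]-3-(3-methylbut-2-en-1-yl)-2-(4,4,5,5-tetramethyl-1,3,2-dioxaborolan-2-yl)phenol, via tricarbonylchromium arene complex 27 (not isolated)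
Conditions: THF, 50 °C, argon; then air, rt
Reagents that add atoms: none
Why: Dötz benzannulation: thermal loss of one CO ligand from 21 lets alkyne 26 bind and insert into the chromium–carbene bond, its prenyl-bearing carbon joining the carbene carbon (C2'–C3'). Insertion of a CO ligand into the new vinylcarbene gives a chromium-bound dienylketene (C4'–C5'), which closes by 6π electrocyclisation onto the terminal vinyl carbon (C5'–C6') and tautomerises to the phenol, held as the tricarbonylchromium complex 27 until air releases 28. The closest known reaction type is the benzannulation of alkenyl(methoxy)carbene chromium complexes with alkynyl pinacolboronates, which puts boron next to the new hydroxyl. Ring B is thus closed as a six-membered carbocycle by a thermal electrocyclic closure of a metal-bound dienylketene, not by a polar cyclisation. No stereocentre is formed: C3 is neither acidic nor bonded to a reacting atom in 21, and the planar chirality of 27 disappears on decomplexation. The selectivity needed is the orientation of the alkyne, and the boronate secures it by preferring the carbon that bonds to the CO-derived carbon, so that prenyl ends up at C3' between the two oxygenated carbons and boron at C4'. Chemoselectivity for the alkyne over the two prenyl alkenes follows from the far higher insertion aptitude of alkynes.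

Step 15
Reactants: 28 4-methoxy-5-[(3R)-5,7-dimethoxy-6-(3-methylbut-2-en-1-yl)chroman-3-yl]-3-(3-methylbut-2-en-1-yl)-2-(4,4,5,5-tetramethyl-1,3,2-dioxaborolan-2-yl)phenol
Product: 29 4-methoxy-5-[(3R)-5,7-dimethoxy-6-(3-methylbut-2-en-1-yl)chroman-3-yl]-3-(3-methylbut-2-en-1-yl)benzene-1,2-diol
Conditions: NaBO3·4H2O, THF/H2O, rt, argon
Reagents that add atoms: sodium perborate (NaBO3·4H2O), [Na+].[Na+].O[B-]1(O)OO[B-](O)(O)OO1
Why: Perborate oxidation of an arylboronate (aryl migration from boron to oxygen at the same carbon); perborate does not epoxidise the prenyl groups, and the air-sensitive catechol should be taken on at once.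

Step 16
Reactants: 29 4-methoxy-5-[(3R)-5,7-dimethoxy-6-(3-methylbut-2-en-1-yl)chroman-3-yl]-3-(3-methylbut-2-en-1-yl)benzene-1,2-diol
Product: 31 5-[(3R)-5,7-dimethoxy-6-(3-methylbut-2-en-1-yl)chroman-3-yl]-2-hydroxy-3-(3-methylbut-2-en-1-yl)cyclohexa-2,5-diene-1,4-dione, via methoxy-ortho-quinone 30 (not isolated)
Conditions: PhI(OAc)2, MeCN/H2O, 0 °C to rt
Reagents that add atoms: water, O
Why: Oxidation of the catechol by trivalent iodine to the ortho-quinone 30, a vinylogous methyl ester that should add water at C2' and lose methanol; the product settles as the hydroxy-para-quinone tautomer 31, and the cold, weakly acidic medium should spare the prenyl groups and C3–H.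

## Compound list

1 | 3,5-dimethoxyphenol | COc1cc(O)cc(OC)c1 | starting material
2 | (3,5-dimethoxyphenoxy)triisopropylsilane | COc1cc(OC)cc(O[Si](C(C)C)(C(C)C)C(C)C)c1 | intermediate
3 | prenyl bromide (1-bromo-3-methylbut-2-ene) | CC(C)=CCBr | starting material
4 | [2,6-dimethoxy-4-(triisopropylsilyloxy)phenyl]lithium (formed in situ) | [Li]c1c(OC)cc(O[Si](C(C)C)(C(C)C)C(C)C)cc1OC | intermediate
5 | [3,5-dimethoxy-4-(3-methylbut-2-en-1-yl)phenoxy]triisopropylsilane | COc1cc(O[Si](C(C)C)(C(C)C)C(C)C)cc(OC)c1CC=C(C)C | intermediate
6 | 3,5-dimethoxy-4-(3-methylbut-2-en-1-yl)phenol | COc1cc(O)cc(OC)c1CC=C(C)C | intermediate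
7 | 6-hydroxy-2,4-dimethoxy-3-(3-methylbut-2-en-1-yl)benzaldehyde | COc1cc(O)c(C=O)c(OC)c1CC=C(C)C | intermediate
8 | acrolein (prop-2-enal) | C=CC=O | starting material
9 | 5,7-dimethoxy-6-(3-methylbut-2-en-1-yl)-2H-chromene-3-carbaldehyde | COc1cc2c(c(OC)c1CC=C(C)C)C=C(C=O)CO2 | intermediate
10 | 5,7-dimethoxy-6-(3-methylbut-2-en-1-yl)-2H-chromene-3-carboxylic acid | COc1cc2c(c(OC)c1CC=C(C)C)C=C(C(=O)O)CO2 | intermediate
11 | (3S)-5,7-dimethoxy-6-(3-methylbut-2-en-1-yl)chroman-3-carboxylic acid | COc1cc2c(c(OC)c1CC=C(C)C)C[C@H](C(=O)O)CO2 | intermediate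
12 | [(3S)-5,7-dimethoxy-6-(3-methylbut-2-en-1-yl)chroman-3-yl](1H-imidazol-1-yl)methanone (formed in situ) | COc1cc2c(c(OC)c1CC=C(C)C)C[C@H](C(=O)n1ccnc1)CO2 | intermediate
13 | (3S)-N-methoxy-N-methyl-5,7-dimethoxy-6-(3-methylbut-2-en-1-yl)chroman-3-carboxamide | COc1cc2c(c(OC)c1CC=C(C)C)C[C@H](C(=O)N(C)OC)CO2 | intermediate
14 | bromomagnesium 1-[(3S)-5,7-dimethoxy-6-(3-methylbut-2-en-1-yl)chroman-3-yl]-1-[methoxy(methyl)amino]ethan-1-olate (tetrahedral adduct, formed in situ, configuration at the new carbon undefined) | COc1cc2c(c(OC)c1CC=C(C)C)C[C@H](C(C)(O[Mg]Br)N(C)OC)CO2 | intermediate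
15 | 1-[(3S)-5,7-dimethoxy-6-(3-methylbut-2-en-1-yl)chroman-3-yl]ethan-1-one | COc1cc2c(c(OC)c1CC=C(C)C)C[C@H](C(C)=O)CO2 | intermediate
16 | N'-{(1E)-1-[(3R)-5,7-dimethoxy-6-(3-methylbut-2-en-1-yl)chroman-3-yl]ethylidene}-2,4,6-triisopropylbenzenesulfonohydrazide | COc1cc2c(c(OC)c1CC=C(C)C)C[C@H](/C(C)=N/NS(=O)(=O)c1c(C(C)C)cc(C(C)C)cc1C(C)C)CO2 | intermediate
17 | chromium hexacarbonyl, Cr(CO)6 | O=C=[Cr](=C=O)(=C=O)(=C=O)(=C=O)=C=O | starting material
18 | N,C-dilithiated hydrazone of 16 (lithium on the sulfonamide nitrogen and on the former methyl carbon, formed in situ) | COc1cc2c(c(OC)c1CC=C(C)C)C[C@H](/C(C[Li])=N/N([Li])S(=O)(=O)c1c(C(C)C)cc(C(C)C)cc1C(C)C)CO2 | intermediate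
19 | {1-[(3R)-5,7-dimethoxy-6-(3-methylbut-2-en-1-yl)chroman-3-yl]ethenyl}lithium (formed in situ) | COc1cc2c(c(OC)c1CC=C(C)C)C[C@H](C([Li])=C)CO2 | intermediate
20 | lithium pentacarbonyl{2-[(3R)-5,7-dimethoxy-6-(3-methylbut-2-en-1-yl)chroman-3-yl]-1-oxidoprop-2-en-1-ylidene}chromate (formed in situ) | COc1cc2c(c(OC)c1CC=C(C)C)C[C@H](C(=C)C(O[Li])=[Cr](=C=O)(=C=O)(=C=O)(=C=O)=C=O)CO2 | intermediate
21 | pentacarbonyl{1-methoxy-2-[(3R)-5,7-dimethoxy-6-(3-methylbut-2-en-1-yl)chroman-3-yl]prop-2-en-1-ylidene}chromium | COc1cc2c(c(OC)c1CC=C(C)C)C[C@H](C(=C)C(OC)=[Cr](=C=O)(=C=O)(=C=O)(=C=O)=C=O)CO2 | intermediate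
22 | ethynylmagnesium bromide | C#C[Mg]Br | starting material
23 | 5-methylhex-4-en-1-yne | CC(C)=CCC#C | intermediate
24 | (5-methylhex-4-en-1-yn-1-yl)lithium (formed in situ) | CC(C)=CCC#C[Li] | intermediate
25 | lithium isopropoxy(5-methylhex-4-en-1-yn-1-yl)(pinacolato)borate (formed in situ) | CC(C)=CCC#C[B-]1(OC(C)C)OC(C)(C)C(C)(C)O1.[Li+] | intermediate
26 | 4,4,5,5-tetramethyl-2-(5-methylhex-4-en-1-yn-1-yl)-1,3,2-dioxaborolane | CC(C)=CCC#CB1OC(C)(C)C(C)(C)O1 | intermediate
27 | tricarbonyl(η6-arene)chromium complex of 28, chromium on ring B (formed in situ) | COc1cc2c(c(OC)c1CC=C(C)C)C[C@H](c1cc(O)c(B3OC(C)(C)C(C)(C)O3)c(CC=C(C)C)c1OC)CO2.[Cr](=C=O)(=C=O)=C=O | intermediate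
28 | 4-methoxy-5-[(3R)-5,7-dimethoxy-6-(3-methylbut-2-en-1-yl)chroman-3-yl]-3-(3-methylbut-2-en-1-yl)-2-(4,4,5,5-tetramethyl-1,3,2-dioxaborolan-2-yl)phenol | COc1cc2c(c(OC)c1CC=C(C)C)C[C@H](c1cc(O)c(B3OC(C)(C)C(C)(C)O3)c(CC=C(C)C)c1OC)CO2 | intermediate
29 | 4-methoxy-5-[(3R)-5,7-dimethoxy-6-(3-methylbut-2-en-1-yl)chroman-3-yl]-3-(3-methylbut-2-en-1-yl)benzene-1,2-diol | COc1cc2c(c(OC)c1CC=C(C)C)C[C@H](c1cc(O)c(O)c(CC=C(C)C)c1OC)CO2 | intermediate
30 | 4-methoxy-5-[(3R)-5,7-dimethoxy-6-(3-methylbut-2-en-1-yl)chroman-3-yl]-3-(3-methylbut-2-en-1-yl)cyclohexa-3,5-diene-1,2-dione (formed in situ) | COc1cc2c(c(OC)c1CC=C(C)C)C[C@H](C1=CC(=O)C(=O)C(CC=C(C)C)=C1OC)CO2 | intermediate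
31 | 5-[(3R)-5,7-dimethoxy-6-(3-methylbut-2-en-1-yl)chroman-3-yl]-2-hydroxy-3-(3-methylbut-2-en-1-yl)cyclohexa-2,5-diene-1,4-dione | COc1cc2c(c(OC)c1CC=C(C)C)C[C@H](C1=CC(=O)C(O)=C(CC=C(C)C)C1=O)CO2 | target

## Step count and risks

Total: 16 steps. Longest linear sequence: 14 steps (steps 1 to 11, then 14, 15 and 16); steps 12 and 13 make the alkynylboronate on a two-step side branch.

**Step 14 (key step).**
- What may go wrong: the regiocontrol of alkyne insertion may erode, because the allyl-type substituent of 26 is not one of the simple alkyl groups for which boron-directed insertion is established. The skipped enyne may also isomerise to an allene before it inserts. Protodeboronation of the ortho-hydroxyaryl boronate may occur during decomplexation and chromatography.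
- Fallback: it sets out from 21 and moves the prenyl group out of the alkyne. Carbene 21 is annulated with commercial 2-ethynyl-4,4,5,5-tetramethyl-1,3,2-dioxaborolane, for which the terminal-alkyne bias and the boron bias point the same way. The tricarbonylchromium complex of the annulation product F1 should release, in air, 4-methoxy-5-[(3R)-5,7-dimethoxy-6-prenylchroman-3-yl]-2-Bpin-phenol F2. NaBO3·4H2O as in step 15 should give 4-methoxy-5-[(3R)-5,7-dimethoxy-6-prenylchroman-3-yl]benzene-1,2-diol F3. PhI(OAc)2 in aqueous acetonitrile as in step 16 should pass through 4-methoxy-5-[(3R)-5,7-dimethoxy-6-prenylchroman-3-yl]cyclohexa-3,5-diene-1,2-dione F4 to 2-hydroxy-5-[(3R)-5,7-dimethoxy-6-prenylchroman-3-yl]cyclohexa-2,5-diene-1,4-dione F5. C-prenylation of the lithium salt of F5 with 3 (LiH, DMSO, rt; the known C-allylation of 2-hydroxyquinone salts at the carbon between carbonyl and hydroxyl) comes back to the route at 31.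

**Step 11.**
- What may go wrong: configurational purity at C3 may be lost, through hydrazone/ene-hydrazine tautomerism in step 10 or through deprotonation on the methine side. Excess n-BuLi may lithiate ring A at C8. The vinyllithium may be captured incompletely by the sparingly soluble Cr(CO)6.
- Fallback: it sets out from 15 and avoids the hydrazone. Kinetic enolisation on the methyl side (KN(SiMe3)2, THF, −78 °C) and trapping with PhNTf2 should give 1-[(3S)-5,7-dimethoxy-6-prenylchroman-3-yl]ethenyl trifluoromethanesulfonate F6. Stannylation (Pd(PPh3)4, Me3SnSnMe3, LiCl, THF, 60 °C) should give trimethyl{1-[(3S)-5,7-dimethoxy-6-prenylchroman-3-yl]ethenyl}stannane F7. Tin–lithium exchange with MeLi at −78 °C comes back to the route at vinyllithium 19, which is carried on to 21 as in step 11.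

**Step 16.**
- What may go wrong: the oxidation may stall at the ortho-quinone stage if addition of water and loss of methanol are slow. The C4' hydroxyl may close onto the neighbouring prenyl group under the acid released. Acetate or water may add to C6' of the quinone.
- Fallback: it sets out from 29 and separates oxidation from methanol loss. Ag2O in dry Et2O should give 30 as an isolated compound. Cold dilute NaOH in THF/H2O under argon should then displace methoxide at C2' by addition–elimination and give the sodium salt of 31 F8, in which the enolate lowers the acidity of C3–H. Brief acidification with cold dilute HCl to pH 3–4 comes back to the route at 31.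

**Step 7.**
- What may go wrong: facial discrimination on the trisubstituted cyclic acid may be insufficient, or the sense of induction may be opposite. The second is answered by the other ligand antipode; the first is not.
- Fallback: it sets out from scalemic 11 and adds a classical resolution. The acid is crystallised as its (S)-1-phenylethylammonium salt F9 (or the salt of the (R)-amine, whichever diastereomer crystallises better in a small screen). Liberation with cold dilute HCl comes back to the route at 11.

**Step 2.**
- What may go wrong: part of the lithiation may occur between the silyloxy and a methoxy group, n-BuLi may attack at silicon, or SN2' allylation may give the reverse-prenyl isomer.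
- Fallback: it sets out from 2 and fixes the position of the metal by a halogen. Bromination with NBS (MeCN, 0 °C), expected at the less shielded position between the two methoxy groups, should give (4-bromo-3,5-dimethoxyphenoxy)triisopropylsilane F10, which its symmetry makes easy to tell from the isomer. Bromine–lithium exchange with n-BuLi at −78 °C comes back to the route at aryllithium 4, which is allylated as in step 2.

## Further compounds

F1 | step 14 | tricarbonyl(η6-arene)chromium complex of F2, chromium on ring B | COc1cc2c(c(OC)c1CC=C(C)C)C[C@H](c1cc(O)c(B3OC(C)(C)C(C)(C)O3)cc1OC)CO2.[Cr](=C=O)(=C=O)=C=O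
F2 | step 14 | 4-methoxy-5-[(3R)-5,7-dimethoxy-6-(3-methylbut-2-en-1-yl)chroman-3-yl]-2-(4,4,5,5-tetramethyl-1,3,2-dioxaborolan-2-yl)phenol | COc1cc2c(c(OC)c1CC=C(C)C)C[C@H](c1cc(O)c(B3OC(C)(C)C(C)(C)O3)cc1OC)CO2
F3 | step 14 | 4-methoxy-5-[(3R)-5,7-dimethoxy-6-(3-methylbut-2-en-1-yl)chroman-3-yl]benzene-1,2-diol | COc1cc2c(c(OC)c1CC=C(C)C)C[C@H](c1cc(O)c(O)cc1OC)CO2
F4 | step 14 | 4-methoxy-5-[(3R)-5,7-dimethoxy-6-(3-methylbut-2-en-1-yl)chroman-3-yl]cyclohexa-3,5-diene-1,2-dione | COc1cc2c(c(OC)c1CC=C(C)C)C[C@H](C1=CC(=O)C(=O)C=C1OC)CO2
F5 | step 14 | 2-hydroxy-5-[(3R)-5,7-dimethoxy-6-(3-methylbut-2-en-1-yl)chroman-3-yl]cyclohexa-2,5-diene-1,4-dione | COc1cc2c(c(OC)c1CC=C(C)C)C[C@H](C1=CC(=O)C(O)=CC1=O)CO2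
F6 | step 11 | 1-[(3S)-5,7-dimethoxy-6-(3-methylbut-2-en-1-yl)chroman-3-yl]ethenyl trifluoromethanesulfonate | COc1cc2c(c(OC)c1CC=C(C)C)C[C@H](C(=C)OS(=O)(=O)C(F)(F)F)CO2
F7 | step 11 | trimethyl{1-[(3S)-5,7-dimethoxy-6-(3-methylbut-2-en-1-yl)chroman-3-yl]ethenyl}stannane | COc1cc2c(c(OC)c1CC=C(C)C)C[C@H](C(=C)[Sn](C)(C)C)CO2
F8 | step 16 | sodium 4-[(3R)-5,7-dimethoxy-6-(3-methylbut-2-en-1-yl)chroman-3-yl]-2-(3-methylbut-2-en-1-yl)-3,6-dioxocyclohexa-1,4-dien-1-olate (sodium salt of 31) | COc1cc2c(c(OC)c1CC=C(C)C)C[C@H](C1=CC(=O)C([O-])=C(CC=C(C)C)C1=O)CO2.[Na+]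
F9 | step 7 | (S)-1-phenylethylammonium (3S)-5,7-dimethoxy-6-(3-methylbut-2-en-1-yl)chroman-3-carboxylate | COc1cc2c(c(OC)c1CC=C(C)C)C[C@H](C(=O)[O-])CO2.C[C@H]([NH3+])c1ccccc1
F10 | step 2 | (4-bromo-3,5-dimethoxyphenoxy)triisopropylsilane | COc1cc(O[Si](C(C)C)(C(C)C)C(C)C)cc(OC)c1Br
A1 | alternative 1 | (3R)-3-[2,4-bis(methoxymethoxy)-3-(3-methylbut-2-en-1-yl)phenyl]-5,7-dimethoxy-6-(3-methylbut-2-en-1-yl)chroman-2-one | COc1cc2c(c(OC)c1CC=C(C)C)C[C@H](c1ccc(OCOC)c(CC=C(C)C)c1OCOC)C(=O)O2
A2 | alternative 1 | [2,4-bis(methoxymethoxy)-3-(3-methylbut-2-en-1-yl)phenyl]acetic acid | COCOc1ccc(CC(=O)O)c(OCOC)c1CC=C(C)C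
A3 | alternative 1 | 3,5-dimethoxy-4-(3-methylbut-2-en-1-yl)-2-[(phenylsulfonyl)methyl]phenol | COc1cc(O)c(CS(=O)(=O)c2ccccc2)c(OC)c1CC=C(C)C
A4 | alternative 1 | 3,5-dimethoxy-6-methylidene-4-(3-methylbut-2-en-1-yl)cyclohexa-2,4-dien-1-one (ortho-quinone methide) | C=C1C(=O)C=C(OC)C(CC=C(C)C)=C1OC
A5 | alternative 2 | (6aR,11aR)-8-hydroxy-1,3,9-trimethoxy-2,10-bis(3-methylbut-2-en-1-yl)pterocarpan (cis ring fusion) | COc1cc2c(c(OC)c1CC=C(C)C)[C@@H]1Oc3c(CC=C(C)C)c(OC)c(O)cc3[C@@H]1CO2
A6 | alternative 2 | 2-methoxy-3-(3-methylbut-2-en-1-yl)cyclohexa-2,5-diene-1,4-dione | COC1=C(CC=C(C)C)C(=O)C=CC1=O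
A7 | alternative 2 | 5,7-dimethoxy-6-(3-methylbut-2-en-1-yl)-2H-chromene | COc1cc2c(c(OC)c1CC=C(C)C)C=CCO2
A8 | alternative 3 | {(3R)-3-[2,4-bis(methoxymethoxy)-3-(3-methylbut-2-en-1-yl)phenyl]-5,7-dimethoxy-6-(3-methylbut-2-en-1-yl)chroman-3-yl}methanol | COc1cc2c(c(OC)c1CC=C(C)C)C[C@](CO)(c1ccc(OCOC)c(CC=C(C)C)c1OCOC)CO2
A9 | alternative 3 | 2-{2-[2,4-bis(methoxymethoxy)-3-(3-methylbut-2-en-1-yl)phenyl]-3-hydroxy-2-(hydroxymethyl)propyl}-3,5-dimethoxy-4-(3-methylbut-2-en-1-yl)phenyl trifluoromethanesulfonate | COc1cc(OS(=O)(=O)C(F)(F)F)c(CC(CO)(CO)c2ccc(OCOC)c(CC=C(C)C)c2OCOC)c(OC)c1CC=C(C)C
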